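A tube in plug flow and a closed flask give every portion of the charge the same 40 min, so spring and midnight are one reckoning, while dawn's stirred tank, with its spread of ages, has to be treated apart.

| flask | Q | remark | time |
|---|---|---|---|
| ochre | 1 M | run made earlier |  |
| red | 0.50 M | run made earlier |  |
| teal | 2 M | run made earlier |  |
| dawn | 1.0 M | one stirred flow tank at steady state, fed with the mixture as stated, mean residence time 40 min |  |
| spring | 1.0 M | plug flow through a tube for 40 min, no back-mixing | 40 min |
| midnight | 1.0 M | a closed flask charged with all of it at once and left for 40 min | 40 min |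

| run | time / min | Z / % | Q / % |
|---|---|---|---|
| ochre | 1.33 | 33.0 | 49.7 |
| ochre | 4.00 | 37.6 | 35.0 |
| ochre | 6.00 | 35.7 | 31.0 |
| ochre | 10.0 | 33.4 | 26.5 |
| ochre | 15.0 | 32.7 | 22.5 |
| ochre | 20.0 | 32.3 | 19.7 |
| ochre | 25.0 | 31.3 | 17.6 |
| red | 4.00 | 43.5 | 32.7 |
| red | 6.00 | 41.3 | 29.1 |
| red | 8.00 | 39.7 | 26.8 |
| red | 15.0 | 36.8 | 22.5 |
| red | 20.0 | 36.2 | 20.9 |
| red | 30.0 | 35.0 | 16.8 |
| red | 50.0 | 34.3 | 13.5 |
| teal | 6.00 | 31.8 | 29.9 |
| teal | 15.0 | 30.0 | 20.0 |
| teal | 20.0 | 29.7 | 16.9 |
| teal | 30.0 | 29.1 | 13.1 |
| teal | 40.0 | 29.5 | 10.9 |
| teal | 50.0 | 28.9 | 8.9 |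

(each reading ± 0.3 percentage points)

- the set-up with the highest amount of Z at the outlet or at the end, in percent of the Q put in ("none" if the first two lie within 2 percentage points) (dawn / spring / midnight / none)
- amount of Z at the outlet or at the end, in percent of the Q put in, dawn
- amount of Z at the outlet or at the end, in percent of the Q put in, spring
- amount of Z at the outlet or at the end, in percent of the Q put in, midnight

- the stated concentrations are those of everything mixed, before any reaction; amounts are the same in each set-up
- the numbers in the tables scatter with a standard deviation of 0.3 percentage points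
- the earlier runs were made in a closed, stirred flask
- a reading or a percentage of Z counts all its forms, free or not
- a reading of Q is of its free form alone

Ochre has midnight's charge but stops at 25.0 min, so we carry it on. From 10.0 min to 25.0 min in ochre, the readings show a net loss of 0.236 of a unit of Z for each unit of free Q that leaves. We call this x, the exchange rate: the points of Z lost per point of free Q lost, which is the point selectivity for Z with its sign turned.

Two extreme versions of midnight can be reckoned in the head. If Q stopped at ochre's last reading, 17.6%, Z stays at 31.3%. If Q kept its last speed, it reaches 11.3% at 40 min, and x brings Z to 29.8%. We expect midnight between them, since ochre's equal time steps of Q shrink, from 2.8 percentage points to 2.1 points, yet continue, so we take the middle, 30.6%.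

In dawn's tank, the liquid younger than 27.7 min makes up half of the whole, and that age lies close to the time of ochre's last reading, so we read about 31.3% for dawn. That stands 0.70 points above our figure for midnight, less than the margin of 2 points.

The forecast also says none, with 30.5% for spring, 30.5% for midnight and, having “weighted the batch Z curve by the residence-time distribution”, 31.5% for dawn, which is higher than our reading.

    Q ⇌ Z + D (K = 0.338 M, k = 0.00744 s⁻¹)
    Z ⇌ G (K = 0.720, k = 0.00252 s⁻¹)
    Q + Z ⇌ J, settled at all times (K = 1.10 M⁻¹)
    Q + D → E (k = 0.00215 M⁻¹ s⁻¹)

The outcome is none: dawn gives 31.8%, spring 30.6% and midnight 30.6%. Midnight ends with free Q at 13.1%, and x, applied from ochre's last reading down to that level, gives 30.2% of Z. Dawn's tank holds Q at 0.207 M, which is 20.7% of the charge, and x, applied upward from ochre's last reading, gives 32.0% against the 31.8% of Z that dawn delivers.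

(The readings stem from a simulated flask with made-up constants, and the scatter is random.)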